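At 40.0 h, the last reading of the grey run, which is the very flask asked about, 84.0 % of the substrate charged stood as target and isomer of the product together.

- grey: substrate 0.050 M; the very flask that is asked about, followed so far
- flask: substrate 0.050 M; time 15 d

grey run (percent of the substrate charged)

| time / h | target / % | isomer of the product / % |
|---|---|---|
| 3.00 | 7 | 8 |
| 8.00 | 15 | 11 |
| 20.0 | 28 | 31 |
| 40.0 | 40 | 44 |

(scatter of a reading: 1.5 percentage points)

- ratio of target to isomer of the product at 1.0 h
- ratio of target to isomer of the product at 15 d

- what was read earlier has a scatter of 1.5 percentage points, one standard deviation

I built the flask up one process at a time. Taking the loss of substrate as the main step, first-order, that reading gave c(substrate) a decay constant of 0.0458 h⁻¹, so a half-life of 15.1 h.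

Next I let the two products form side by side and froze what the late readings held nearly constant. It was 47.5 % at 20.0 h and 47.6 % at 40.0 h: the target share, target over the sum of both products, or selectivity. With that share, c(target)/c(isomer of the product) is 0.909 at both asked times.

Then I added a delay. At 8.00 h the constant and the share gave 14.6 % target, and 15 % was read, but they gave 16.1 % isomer of the product, and 11 % was read. That is a shortfall of 5.1 percentage points against a scatter of 1.5 points. One reading is thin, and at 3.00 h the isomer of the product read 8 %, more than the 6.73 % they gave, yet I took the shortfall as a holding stage ahead of the isomer, which lifts the early ratio, so I committed to a ratio above 0.909 at 1.0 h, without a figure. Exchange between the products I could not read from these runs, so at 15 d I kept 0.909, with 47.6 % of the charge as target.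

The forecast gave 0.9 at 1.0 h and 0.9 at 15 d, and of the 8.00 h reading it said “I treat it as a misreading rather than as chemistry”, where I differed. The flask gives 2.49 at 1.0 h and 0.764 at 15 d.

    substrate ⇌ other conformer (K = 2.70, k = 0.0240 h⁻¹)
    substrate → target (k = 0.0210 h⁻¹)
    other conformer → isomer of the product (k = 0.930 h⁻¹)
    target ⇌ isomer of the product (K = 1.70, k = 8.40 × 10⁻⁴ h⁻¹)

At 15.0 d the flask stands 4.3 points below the target share I read, with 45.0 % target at 7.50 d and 43.3 % at 15.0 d. The same reckoning on the neighbouring flask, charged with 0.085 M of substrate, took over the share read from the grey run and again gave 47.6 % of its charge as target. That flask gives 2.49 at 1.0 h and 0.764 at 15 d, and at 15 d it holds 43.3 % target and 56.7 % isomer of the product.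

The data were computed for substances that don't exist, noise included.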